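**Assumptions and naming convention (one line each).** The ketoreductase is picked from a commercial screening panel; but-1-yne and triethyl 4-phosphonocrotonate count as commercial. Core locants in names: ring A = C1, C2, C3, C4, C5, C10; ring B = C5, C6, C7, C8, C9, C10; methyls sit on C4 and C5; β = face of the C5 methyl, α = the opposite face.

## Retrosynthetic overview

1. Last bond: the C3–O ester, by Yamaguchi coupling of core alcohol 21 with the silyl-protected (S)-dienoic acid 35, then global desilylation.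
2. Core oxidation pattern: C7–OH by α′-hydroxylation of the dienone; C1=C2 by dehydrogenation of the enone; the C3 carbinol by ketoreductase reduction of ene-dione 13.
3. Ene-dione 13 comes from (S)-Wieland–Miescher ketone by alkylative 1,2-carbonyl transposition (enol triflate, methyl coupling, hydroboration, oxidation) with the enone masked as a dithiolane.
4. Ring order: ring A is the ring of 2-methylcyclohexane-1,3-dione; ring B is closed onto it by L-proline-catalysed aldol condensation, which sets the quaternary C5 centre first.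
5. Acid 35: Sharpless epoxidation sets the tertiary carbinol; epoxy iodide opening, ozonolysis and a vinylogous Horner–Wadsworth–Emmons reaction build the dienoate.

## Route

**Step 1**
Reactants: 1 2-methylcyclohexane-1,3-dione; 2 but-3-en-2-one (methyl vinyl ketone)
Product: 3 2-methyl-2-(3-oxobutyl)cyclohexane-1,3-dione
Conditions: AcOH (cat.), hydroquinone (cat.), H2O, 75 °C
Reagents that add atoms: none
Why: Michael addition of the acidic 2-methyl-1,3-dione to the enone (first half of a Robinson annulation) gives the achiral triketone, with no stereocentre formed.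

**Step 2**
Reactants: 3 2-methyl-2-(3-oxobutyl)cyclohexane-1,3-dione
Product: 5 (S)-Wieland–Miescher ketone (5β-methyl-Δ9(10)-octalin-4,8-dione), via ketol 4 (not isolated)
Conditions: L-proline (5 mol%), DMSO, 35 °C, 4 d; recrystallise (Et2O) to ≥99% ee
Reagents that add atoms: none
Why: In this Hajos–Parrish–Eder–Sauer–Wiechert reaction the proline enamine attacks one of the two enantiotopic ring carbonyls, which sets the quaternary C5 centre as (S) and closes ring B after in-situ dehydration of the ketol.

**Step 3**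
Reactants: 5 (S)-Wieland–Miescher ketone
Product: 6 C8-spiro-1,3-dithiolane of 5 (8,8-ethylenedithio-5β-methyl-Δ9(10)-octalin-4-one)
Conditions: HSCH2CH2SH (1.05 equiv), p-TsOH (cat.), AcOH, rt
Reagents that add atoms: ethane-1,2-dithiol, SCCS
Why: Chemoselective dithioketalisation occurs at the conjugated ketone through its stabilised allylic thionium ion, while the hindered neopentyl C4 ketone stays free and the alkene stays at C9=C10.

**Step 4**
Reactants: 6 C8-dithiolane C4-ketone
Product: 8 C3=C4 enol triflate (4-triflyloxy-5β-methyl-3,9(10)-diene C8-dithiolane), via potassium enolate 7 (not isolated)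
Conditions: KN(SiMe3)2, THF, −78 °C; PhNTf2, −78 → 0 °C
Reagents that add atoms: N-phenylbis(trifluoromethanesulfonimide), O=S(=O)(N(c1ccccc1)S(=O)(=O)C(F)(F)F)C(F)(F)F
Why: Enolate O-triflation is regiodefined because the C4 ketone can enolise only towards C3 (C5 is quaternary).

**Step 5**
Reactants: 8 C3=C4 enol triflate
Product: 9 4,5β-dimethyl-3,9(10)-diene C8-dithiolane
Conditions: MeMgBr, Fe(acac)3 (5 mol%), THF/NMP, −20 → 0 °C
Reagents that add atoms: methylmagnesium bromide, C[Mg]Br
Why: Iron-catalysed Kumada-type cross-coupling of the alkenyl triflate installs the C4 methyl group on the ring alkene.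

**Step 6**
Reactants: 9 4,5β-dimethyl-3,9(10)-diene C8-dithiolane
Product: 11 3α-hydroxy-4β,5β-dimethyl-Δ9(10)-octalin C8-dithiolane, via alkylborane 10 (not isolated)
Conditions: BH3·THF (1.2 equiv), THF, 0 °C; then 3 M NaOH, 30% H2O2, 0 °C
Reagents that add atoms: hydrogen peroxide, OO
Why: Brown hydroboration–oxidation adds H and B syn and anti-Markovnikov to the C3=C4 alkene from the α face opposite the axial C5 methyl (the C9=C10 alkene is shielded by the dithiolane and the quaternary carbon), which sets the 4β-methyl cis to the C5 methyl and the 3α-OH with retention at boron.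

**Step 7**
Reactants: 11 3α-alcohol
Product: 12 4β,5β-dimethyl-Δ9(10)-octalin-3-one C8-dithiolane
Conditions: (COCl)2, DMSO, CH2Cl2, −78 °C; Et3N, → 0 °C
Reagents that add atoms: none
Why: Swern oxidation gives the C3 ketone without touching the dithiolane, and the adjacent 4β-methyl is equatorial and so configurationally stable.

**Step 8**
Reactants: 12 C3-ketone C8-dithiolane
Product: 13 (4aR,5R)-4a,5-dimethyl-4,4a,7,8-tetrahydronaphthalene-2,6(3H,5H)-dione (4β,5β-dimethyl-Δ9(10)-octalin-3,8-dione)
Conditions: MeI (excess), CaCO3, MeCN/H2O (4:1), 45 °C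
Reagents that add atoms: water, O
Why: Alkylative hydrolysis of the dithiolane (S-methylation, then hydrolysis of the allylic sulfonium ion) unmasks the enone under near-neutral conditions.

**Step 9**
Reactants: 13 ene-dione
Product: 14 (4aR,5R,6S)-6-hydroxy-4a,5-dimethyl-4,4a,5,6,7,8-hexahydronaphthalen-2(3H)-one (3β-hydroxy-4β,5β-dimethyl-Δ9(10)-octalin-8-one)
Conditions: ketoreductase (Prelog-selective, NADPH-dependent), NADP+ (cat.), i-PrOH (10 vol%), KH2PO4/K2HPO4 buffer pH 7.0, DMSO (5 vol%), 30 °C
Reagents that add atoms: none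
Why: Biocatalytic carbonyl reduction by the ketoreductase touches only the saturated C3 ketone and delivers hydride to the α face under enzyme control to give the axial 3β (S) alcohol, the same sense as the substrate bias from the syn-axial C5 methyl.

**Step 10**
Reactants: 14 3β-hydroxy enone
Product: 15 3β-(triethylsilyloxy)-4β,5β-dimethyl-Δ9(10)-octalin-8-one
Conditions: Et3SiOTf, 2,6-lutidine, CH2Cl2, −78 °C
Reagents that add atoms: triethylsilyl trifluoromethanesulfonate, CC[Si](CC)(CC)OS(=O)(=O)C(F)(F)F
Why: Silylation with a silyl triflate and a hindered base protects the hindered axial alcohol as an acid-labile TES ether.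

**Step 11**
Reactants: 15 3β-TES enone
Product: 17 3β-(triethylsilyloxy)-4β,5β-dimethyl-1,9(10)-dien-8-one, via silyl dienol ether 16 (not isolated)
Conditions: TBSOTf, Et3N, CH2Cl2, 0 °C → rt; then DDQ (1.05 equiv), 2,6-lutidine, CH2Cl2, 0 °C
Reagents that add atoms: none
Why: Soft enolisation gives the thermodynamically favoured extended silyl dienol ether, and DDQ dehydrogenation (hydride abstraction at C2, then loss of silicon) gives the linear dienone, as in the classical 3,5-dienol ether to 4,6-dienone oxidation.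

**Step 12**
Reactants: 17 dienone
Product: 19 7α-hydroxy-3β-(triethylsilyloxy)-4β,5β-dimethyl-1,9(10)-dien-8-one, via sodium dienolate 18 (not isolated)
Conditions: NaN(SiMe3)2, THF, −78 °C; (±)-2-(phenylsulfonyl)-3-phenyloxaziridine, −78 °C; aq. NH4Cl
Reagents that add atoms: 2-(phenylsulfonyl)-3-phenyloxaziridine, O=S(=O)(N1OC1c1ccccc1)c1ccccc1
Why: In this Davis α′-hydroxylation, kinetic deprotonation at C7 gives the cross-conjugated dienolate, which is oxidised from the α face anti to the axial C5 methyl to give the equatorial 7α (R) alcohol, also the thermodynamically preferred epimer.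

**Step 13**
Reactants: 19 7α-hydroxy dienone
Product: 20 7α-(tert-butyldimethylsilyloxy)-3β-(triethylsilyloxy)-4β,5β-dimethyl-1,9(10)-dien-8-one
Conditions: TBSCl, imidazole, DMF, rt
Reagents that add atoms: tert-butyldimethylsilyl chloride, CC(C)(C)[Si](C)(C)Cl
Why: Silylation of the unhindered α-ketol hydroxyl installs the more robust TBS ether.

**Step 14**
Reactants: 20 bis-silyl ether
Product: 21 3β-hydroxy-7α-(tert-butyldimethylsilyloxy)-4β,5β-dimethyl-1,9(10)-dien-8-one
Conditions: PPTS (0.2 equiv), MeOH/CH2Cl2 (1:1), 0 °C → rt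
Reagents that add atoms: none
Why: Selective acid-catalysed methanolysis removes the TES ether, which cleaves far faster than the TBS ether.

**Step 15**
Reactants: 22 but-1-yne
Product: 25 (E)-3-methylpent-2-en-1-ol, via alkenylalane 23 (not isolated), via lithium alanate 24 (not isolated)
Conditions: Me3Al, Cp2ZrCl2 (0.2 equiv), CH2Cl2, 0 °C → rt; n-BuLi, −78 → 0 °C; (CH2O)n, THF, rt; 3 M HCl work-up
Reagents that add atoms: trimethylaluminium, C[Al](C)C; paraformaldehyde (formaldehyde unit), C=O
Why: Negishi zirconium-catalysed carboalumination adds Me and Al syn across the alkyne to give the (E)-alkenylalane, whose ate complex is hydroxymethylated with retention of geometry.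

**Step 16**
Reactants: 25 (E)-3-methylpent-2-en-1-ol
Product: 26 [(2S,3S)-3-ethyl-3-methyloxiran-2-yl]methanol
Conditions: Ti(Oi-Pr)4 (5 mol%), L-(+)-diethyl tartrate (6 mol%), t-BuOOH, 4 Å MS, CH2Cl2, −20 °C
Reagents that add atoms: tert-butyl hydroperoxide, CC(C)(C)OO
Why: Sharpless asymmetric epoxidation with L-(+)-tartrate delivers oxygen to one face of the (E)-allylic alcohol (as for geraniol), which sets the tertiary C–O centre as (S).

**Step 17**
Reactants: 26 epoxy alcohol
Product: 27 (2S,3R)-2-ethyl-3-(iodomethyl)-2-methyloxirane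
Conditions: I2, PPh3, imidazole, CH2Cl2, 0 °C
Reagents that add atoms: iodine, II
Why: Appel-type (Garegg–Samuelsson) iodination converts the primary alcohol to the iodide without opening the epoxide.

**Step 18**
Reactants: 27 epoxy iodide
Product: 29 (S)-triethyl[(3-methylpent-1-en-3-yl)oxy]silane, via lithium alkoxide 28 (not isolated)
Conditions: n-BuLi (1.05 equiv), THF, −78 °C; then Et3SiOTf, −78 → 0 °C
Reagents that add atoms: triethylsilyl trifluoromethanesulfonate, CC[Si](CC)(CC)OS(=O)(=O)C(F)(F)F
Why: Iodine–lithium exchange followed by β-elimination opens the epoxide at the secondary C–O bond, so the tertiary C–O bond keeps its (S) configuration in the transposed allylic alkoxide, which is silylated in the same flask.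

**Step 19**
Reactants: 29 allylic TES ether
Product: 31 (S)-2-methyl-2-(triethylsilyloxy)butanal, via ozonide 30 (not isolated)
Conditions: O3, CH2Cl2, −78 °C; PPh3, −78 °C → rt
Reagents that add atoms: ozone, [O-][O+]=O
Why: Ozonolysis with reductive work-up cleaves the vinyl group to the aldehyde, whose quaternary α-carbon cannot epimerise.

**Step 20**
Reactants: 31 (S)-2-methyl-2-(triethylsilyloxy)butanal; 32 triethyl (E)-4-phosphonocrotonate
Product: 34 ethyl (2E,4E,6S)-6-methyl-6-(triethylsilyloxy)octa-2,4-dienoate, via lithiated phosphonate 33 (not isolated)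
Conditions: LiN(SiMe3)2, THF, −78 → 0 °C
Reagents that add atoms: none
Why: The vinylogous Horner–Wadsworth–Emmons olefination forms the new C4=C5 bond E-selectively with the hindered aldehyde and keeps the E geometry of the phosphonate at C2=C3.

**Step 21**
Reactants: 34 dienoate ethyl ester
Product: 35 (2E,4E,6S)-6-methyl-6-(triethylsilyloxy)octa-2,4-dienoic acid
Conditions: LiOH·H2O, THF/MeOH/H2O (3:1:1), rt; 1 M HCl to pH 4 at 0 °C
Reagents that add atoms: lithium hydroxide, [Li+].[OH-]
Why: Saponification cleaves the ethyl ester while the tertiary TES ether survives the base.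

**Step 22**
Reactants: 21 core alcohol; 35 dienoic acid
Product: 37 bis-silyl ether of the target (3β-dienoate with 7α-OTBS and side-chain OTES), via mixed anhydride 36 (not isolated)
Conditions: 35, 2,4,6-Cl3C6H2COCl, Et3N, THF, rt; then 21, DMAP, toluene, rt → 40 °C
Reagents that add atoms: none
Why: Yamaguchi esterification acylates the hindered axial 3β-alcohol through the DMAP-activated mixed anhydride with retention at C3.

**Step 23**
Reactants: 37 bis-silyl ether
Product: 38 CNP0260852.4
Conditions: HF·pyridine, pyridine, THF, 0 °C → rt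
Reagents that add atoms: none
Why: Fluoride-mediated global desilylation under pyridine-buffered conditions removes the TBS and TES ethers and leaves the ester, the dienone and the α-ketol intact.

## Compound list

1 | 2-methylcyclohexane-1,3-dione | CC1C(=O)CCCC1=O | starting material
2 | but-3-en-2-one (methyl vinyl ketone) | CC(=O)C=C | starting material
3 | 2-methyl-2-(3-oxobutyl)cyclohexane-1,3-dione | CC(=O)CCC1(C)C(=O)CCCC1=O | intermediate
4 | cis-fused ketol, 10β-hydroxy-5β-methyldecalin-4,8-dione (not isolated) | C1CC[C@]2(O)CC(=O)CC[C@]2(C)C1=O | intermediate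
5 | (S)-Wieland–Miescher ketone, (8aS)-8a-methyl-3,4,8,8a-tetrahydronaphthalene-1,6(2H,7H)-dione | C1CCC2=CC(=O)CC[C@]2(C)C1=O | intermediate
6 | 8,8-ethylenedithio-5β-methyl-Δ9(10)-octalin-4-one (C8 spiro-1,3-dithiolane) | C1CCC2=CC3(SCCS3)CC[C@]2(C)C1=O | intermediate
7 | potassium 3-en-4-olate of 6 (not isolated) | C1=C([O-])[C@@]2(C)CCC3(SCCS3)C=C2CC1.[K+] | intermediate
8 | 4-(trifluoromethanesulfonyloxy)-5β-methyl-3,9(10)-diene C8-dithiolane | C1=C(OS(=O)(=O)C(F)(F)F)[C@@]2(C)CCC3(SCCS3)C=C2CC1 | intermediate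
9 | 4,5β-dimethyl-3,9(10)-diene C8-dithiolane | C1=C(C)[C@@]2(C)CCC3(SCCS3)C=C2CC1 | intermediate
10 | 3α-boryl-4β,5β-dimethyl-Δ9(10)-octalin C8-dithiolane (not isolated) | B[C@@H]1CCC2=CC3(SCCS3)CC[C@]2(C)[C@H]1C | intermediate
11 | 3α-hydroxy-4β,5β-dimethyl-Δ9(10)-octalin C8-dithiolane | O[C@@H]1CCC2=CC3(SCCS3)CC[C@]2(C)[C@H]1C | intermediate
12 | 4β,5β-dimethyl-Δ9(10)-octalin-3-one C8-dithiolane | O=C1CCC2=CC3(SCCS3)CC[C@]2(C)[C@H]1C | intermediate
13 | (4aR,5R)-4a,5-dimethyl-4,4a,7,8-tetrahydronaphthalene-2,6(3H,5H)-dione | O=C1CCC2=CC(=O)CC[C@]2(C)[C@H]1C | intermediate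
14 | (4aR,5R,6S)-6-hydroxy-4a,5-dimethyl-4,4a,5,6,7,8-hexahydronaphthalen-2(3H)-one | O[C@H]1CCC2=CC(=O)CC[C@]2(C)[C@H]1C | intermediate
15 | 3β-(triethylsilyloxy)-4β,5β-dimethyl-Δ9(10)-octalin-8-one | CC[Si](CC)(CC)O[C@H]1CCC2=CC(=O)CC[C@]2(C)[C@H]1C | intermediate
16 | 8-(tert-butyldimethylsilyloxy)-3β-(triethylsilyloxy)-4β,5β-dimethyl-1(10),8-diene (not isolated) | CC[Si](CC)(CC)O[C@H]1CC=C2C=C(O[Si](C)(C)C(C)(C)C)CC[C@]2(C)[C@H]1C | intermediate
17 | 3β-(triethylsilyloxy)-4β,5β-dimethyl-1,9(10)-dien-8-one | CC[Si](CC)(CC)O[C@H]1C=CC2=CC(=O)CC[C@]2(C)[C@H]1C | intermediate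
18 | sodium 1,7,9(10)-trien-8-olate of 17 (not isolated) | CC[Si](CC)(CC)O[C@H]1C=CC2=CC([O-])=CC[C@]2(C)[C@H]1C.[Na+] | intermediate
19 | 7α-hydroxy-3β-(triethylsilyloxy)-4β,5β-dimethyl-1,9(10)-dien-8-one | CC[Si](CC)(CC)O[C@H]1C=CC2=CC(=O)[C@H](O)C[C@]2(C)[C@H]1C | intermediate
20 | 7α-(tert-butyldimethylsilyloxy)-3β-(triethylsilyloxy)-4β,5β-dimethyl-1,9(10)-dien-8-one | CC[Si](CC)(CC)O[C@H]1C=CC2=CC(=O)[C@H](O[Si](C)(C)C(C)(C)C)C[C@]2(C)[C@H]1C | intermediate
21 | 3β-hydroxy-7α-(tert-butyldimethylsilyloxy)-4β,5β-dimethyl-1,9(10)-dien-8-one | O[C@H]1C=CC2=CC(=O)[C@H](O[Si](C)(C)C(C)(C)C)C[C@]2(C)[C@H]1C | intermediate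
22 | but-1-yne | CCC#C | starting material
23 | (E)-dimethyl(2-methylbut-1-en-1-yl)alane (not isolated) | CC/C(C)=C/[Al](C)C | intermediate
24 | lithium butyl(dimethyl)[(E)-2-methylbut-1-en-1-yl]alanate (not isolated) | CC/C(C)=C/[Al-](C)(C)CCCC.[Li+] | intermediate
25 | (E)-3-methylpent-2-en-1-ol | CC/C(C)=C/CO | intermediate
26 | [(2S,3S)-3-ethyl-3-methyloxiran-2-yl]methanol | CC[C@]1(C)O[C@H]1CO | intermediate
27 | (2S,3R)-2-ethyl-3-(iodomethyl)-2-methyloxirane | CC[C@]1(C)O[C@H]1CI | intermediate
28 | lithium (S)-3-methylpent-1-en-3-olate (not isolated) | CC[C@](C)([O-])C=C.[Li+] | intermediate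
29 | (S)-triethyl[(3-methylpent-1-en-3-yl)oxy]silane | CC[C@](C)(O[Si](CC)(CC)CC)C=C | intermediate
30 | 3-[(S)-2-(triethylsilyloxy)butan-2-yl]-1,2,4-trioxolane, epimers at the ring carbon (not isolated) | CC[C@](C)(O[Si](CC)(CC)CC)C1OCOO1 | intermediate
31 | (S)-2-methyl-2-(triethylsilyloxy)butanal | CC[C@](C)(O[Si](CC)(CC)CC)C=O | intermediate
32 | triethyl (E)-4-phosphonocrotonate | CCOC(=O)/C=C/CP(=O)(OCC)OCC | starting material
33 | lithiated triethyl 4-phosphonocrotonate (not isolated) | CCOC(=O)/C=C/[CH-]P(=O)(OCC)OCC.[Li+] | intermediate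
34 | ethyl (2E,4E,6S)-6-methyl-6-(triethylsilyloxy)octa-2,4-dienoate | CC[C@](C)(O[Si](CC)(CC)CC)/C=C/C=C/C(=O)OCC | intermediate
35 | (2E,4E,6S)-6-methyl-6-(triethylsilyloxy)octa-2,4-dienoic acid | CC[C@](C)(O[Si](CC)(CC)CC)/C=C/C=C/C(=O)O | intermediate
36 | mixed anhydride of 35 with 2,4,6-trichlorobenzoic acid (not isolated) | CC[C@](C)(O[Si](CC)(CC)CC)/C=C/C=C/C(=O)OC(=O)c1c(Cl)cc(Cl)cc1Cl | intermediate
37 | 7α-O-TBS, side-chain O-TES ether of the target | CC[C@](C)(O[Si](CC)(CC)CC)/C=C/C=C/C(=O)O[C@H]1C=CC2=CC(=O)[C@H](O[Si](C)(C)C(C)(C)C)C[C@]2(C)[C@H]1C | intermediate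
38 | CNP0260852.4, (1R,2S,7R,8aR)-7-hydroxy-1,8a-dimethyl-6-oxo-1,2,6,7,8,8a-hexahydronaphthalen-2-yl (2E,4E,6S)-6-hydroxy-6-methylocta-2,4-dienoate | CC[C@](C)(O)/C=C/C=C/C(=O)O[C@H]1C=CC2=CC(=O)[C@H](O)C[C@]2(C)[C@H]1C | target

## Step count and risk

Total: 23 steps. Longest linear sequence: 16 steps (steps 1–14, 22, 23, from 1 to 38); the side-chain branch is 7 steps (15–21).

The three steps most likely to fail:

**Step 6 (chemoselective hydroboration in the presence of the C9=C10 alkene and sulfur).** The fallback sets out from 9 and comes back at 13. MeI/CaCO3 in aqueous MeCN first unmasks the enone to give 4,5β-dimethyl-3,9(10)-dien-8-one F1. mCPBA/NaHCO3 in CH2Cl2 at 0 °C then epoxidises only the electron-rich C3=C4 alkene (the enone alkene is inert) from the α face, giving 3α,4α-epoxy-4β,5β-dimethyl-Δ9(10)-octalin-8-one F2. BF3·OEt2 in toluene at −78 °C triggers a Meinwald rearrangement (hydride shift from C3 to the tertiary C4 cation), and brief DBU equilibration places the C4 methyl in the equatorial β position, giving 13. This replaces steps 6–8.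

**Step 11 (regiochemistry of soft enolisation and over-oxidation by DDQ).**

**Step 12 (enolate oxidation of the dienone).** The fallback sets out from 17 and comes back at 19. Mn(OAc)3 in refluxing benzene acetoxylates the α′ position through the manganese enolate, anti to the angular methyl, giving 7α-acetoxy-3β-(triethylsilyloxy)-4β,5β-dimethyl-1,9(10)-dien-8-one F3. A lipase (a serine hydrolase, for example from Candida rugosa) in phosphate buffer pH 7/toluene at 30 °C then removes the acetate without base, giving 19.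

## Further compounds

F1 | step 6 | 4,5β-dimethyl-3,9(10)-dien-8-one | C1=C(C)[C@@]2(C)CCC(=O)C=C2CC1
F2 | step 6 | 3α,4α-epoxy-4β,5β-dimethyl-Δ9(10)-octalin-8-one | O1[C@@H]2CCC3=CC(=O)CC[C@]3(C)[C@]12C
F3 | step 12 | 7α-acetoxy-3β-(triethylsilyloxy)-4β,5β-dimethyl-1,9(10)-dien-8-one | CC[Si](CC)(CC)O[C@H]1C=CC2=CC(=O)[C@H](OC(C)=O)C[C@]2(C)[C@H]1C
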